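1. Amounts first: this flask starts with 1.0 M of substrate and 50 mM of catalyst under a gas phase held at 42 mM, with [dissolved gas] at nil. The substrate charge is 23.8 times the saturation concentration, and each substrate consumed, on either route, takes one dissolved gas. So the gas must cross during the run. Dissolved gas and substrate give uncatalysed product, or target with catalyst, and target exchanges with its isomer.

| setting | west | east | north-east | flask |
|---|---|---|---|---|
| substrate | 1.4 M | 2.2 M | 1 M | 1.0 M |
| gas phase | 42 mM (held) | 42 mM (held) | 42 mM (held) | 42 mM (held) |
| catalyst | 50 mM | 50 mM | 100 mM | 50 mM |
| remark | run made earlier | run made earlier | run made earlier |  |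
| time |  |  |  | 25 h |

- west (time / h: target / %, substrate / %): 2.00: 2, 94; 5.00: 13, 81; 10.0: 18, 63; 15.0: 22, 46; 20.0: 29, 27
- east (time / h: target / %, substrate / %): 4.00: 7, 89; 8.00: 11, 79; 12.0: 12, 71; 15.0: 19, 64; 20.0: 18, 53
- north-east (time / h: target / %, substrate / %): 1.50: 6, 96; 3.00: 10, 83; 6.00: 21, 70; 10.0: 28, 46; 20.0: 47, 9

(scatter of a reading: 1.5 percentage points)

- at the start none of the gas is dissolved
- what was read earlier has a scatter of 1.5 percentage points, one standard deviation
- steps thought possible: target <-> isomer of the product; substrate + dissolved gas -> uncatalysed product; gas phase <-> dissolved gas; substrate + dissolved gas + catalyst -> catalyst + target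

- Sunday's: doubling the amount of catalyst, all else as stated
- Monday's: doubling the transfer coefficient of the gas phase, all else as stated
- Tuesday's: doubling the saturation concentration of gas phase, all else as stated

- amount of target at 25 h, in percent of the substrate charged
- the change that raises the amount of target at 25 h, in percent of the substrate charged most ("none" if none brings more than 2 percentage points) (Sunday's / Monday's / Tuesday's / none)
- amount of target at 25 h, in percent of the substrate charged, after Sunday's

2. The first instants belong to transfer: without dissolved gas, neither route to product can start.

3. In the middle I read the loss of substrate per hour. The west run gives 0.0521 M h⁻¹, which I call the gas supply: a reading of the substrate consumed per hour, taken on the supposition that transfer is the rate-limiting step. The east run has 1.57 times the substrate, yet it loses 0.0495 M h⁻¹, less than proportion asks. The north-east run has twice the catalyst and loses 0.0588 M h⁻¹ up to its fourth reading, less than double the supply.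

4. For the end I divide the charge by the supply: as an estimate, the gas delivered equals the substrate charged after 19.2 h, which is shorter than 25 h. So I expect the rise of target in this flask to slow late on, while target can still pass to its isomer. On the same estimate, twice the supply brings that moment to 9.60 h, which leaves target longer in that late stage.

5. The forecast says 35%, names Sunday's as the best change, and gives 41% after it. Its ground: “limited by gas transfer”.

6. The flask gives 34.9% of target, and 43.9% after Sunday's, a gain of 8.9 percentage points; Monday's brings −1.6 points and Tuesday's −2.2 points.

    target ⇌ isomer of the product (K = 0.970, k = 0.0790 h⁻¹)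
    substrate + dissolved gas → uncatalysed product (k = 3.80 M⁻¹ h⁻¹)
    gas phase ⇌ dissolved gas, rate k3*(csat - [dissolved gas]) (kL = 1.40 h⁻¹)
    substrate + dissolved gas + catalyst → catalyst + target (k = 120 M⁻² h⁻¹)

7. With the other amounts and the time held, target at 25 h has moved by 5 points from the value of this flask at 36.1 mM or 71.4 mM of catalyst, so a charge of catalyst wrong by that much is what would part the flask from the forecast's 35%. The gas supply leaves 34.9% of substrate in this flask at 12.5 h, and the flask holds 40.5%. In the flask charged with 2.5 M of substrate, it leaves 47.9% at 25 h, and that flask holds 45.8%.

(The readings were generated by integration with made-up constants, and the scatter is random.)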